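**Retrosynthetic overview** (chain carbons C1'–C24', with C1' = OCH2; ring carbons C-1 to C-6)
1. Gentiside K ⇐ tetracosyl 2,3-diacetoxybenzoate by deacetylation. This ester ⇐ stearic acid + 8-[(2,3-diacetoxybenzoyl)oxy]octanoic acid by forming C7'–C8' in an anodic double decarboxylation (crossed Kolbe coupling), a radical union of two carbons of like polarity.
2. Enabling feature: C7' and C8' lie in the unbranched, heteroatom-free polymethylene chain, and C7' is six CH2 groups away from the ester oxygen. Cut there, both carbons are primary, unstabilised radical centres that couple rather than over-oxidise. C8'–C24' is stearic acid minus CO2, and C1'–C7' is an 8-oxyoctanoic acid minus CO2.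
3. The benzene ring is the only other oxidisable site. With the oxygens on C-2 and C-3 acetylated next to the C-1 ester, it carries only acyl-type groups and should outlast carboxylate discharge.
4. Acid partner ⇐ 2,3-dihydroxybenzoic acid + tert-butyl 8-bromooctanoate, by carboxylate alkylation, acetylation and tert-butyl acidolysis.
5. No ring is formed. The benzene ring is bought with 2,3-dihydroxybenzoic acid.

Key step: step 4

Remark: the target has no stereocentre and no stereogenic double bond, so the given structure is its only stereoisomer and no step has to control configuration.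

Step 1
Reactants: 1 2,3-dihydroxybenzoic acid; 2 tert-butyl 8-bromooctanoate
Product: 3 tert-butyl 8-[(2,3-dihydroxybenzoyl)oxy]octanoate
Conditions: KHCO3 (1.2 equiv), DMF, N2, 50 °C
Reagents that add atoms: none
Why: This is a chemoselective SN2 O-alkylation of a carboxylate, because hydrogencarbonate deprotonates only the CO2H (pKa about 3) and not the phenols (pKa about 10), so the primary bromide should meet a single nucleophile.

Step 2
Reactants: 3 tert-butyl 8-[(2,3-dihydroxybenzoyl)oxy]octanoate
Product: 4 tert-butyl 8-{[2,3-bis(acetyloxy)benzoyl]oxy}octanoate
Conditions: Ac2O (3 equiv), pyridine (4 equiv), DMAP (5 mol%), CH2Cl2, 0 °C to rt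
Reagents that add atoms: acetic anhydride, CC(=O)OC(C)=O
Why: DMAP-catalysed O-acetylation of both phenols is routine, leaves both esters untouched and turns the electron-rich catechol into an electron-poor arene.

Step 3
Reactants: 4 tert-butyl 8-{[2,3-bis(acetyloxy)benzoyl]oxy}octanoate
Product: 5 8-{[2,3-bis(acetyloxy)benzoyl]oxy}octanoic acid
Conditions: TFA/CH2Cl2 (1:3), rt; co-evaporation with toluene
Reagents that add atoms: none
Why: Acidolysis of a tert-butyl ester through the tert-butyl cation (loss of isobutene) is selective, since aryl acetates and the primary alkyl benzoate are inert to anhydrous TFA.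

Step 4
Reactants: 5 8-{[2,3-bis(acetyloxy)benzoyl]oxy}octanoic acid; 6 stearic acid (octadecanoic acid)
Product: 7 tetracosyl 2,3-bis(acetyloxy)benzoate
Conditions: 6 (5 equiv), Me4NOH·5H2O (10 mol% of total acid, mixed with 6 before 5 is added), acetone, undivided cell, RVC | RVC, square-wave alternating polarity (ca. 50 ms pulses), constant current, 35–40 °C, until 5 is consumed
Reagents that add atoms: none
Why: In the anodic half-cycles both carboxylates are oxidised by one electron and lose CO2, giving the heptadecyl and 7-(aroyloxy)heptyl radicals in a thin radical-rich layer at the vitreous carbon surface, where they combine to the C7'–C8' bond, while in the cathodic half-cycles carboxyl protons are reduced to H2 and the carboxylates are regenerated. The closest known reaction type is the mixed (crossed) Kolbe electrolysis of a fatty acid with an ω-functionalised alkanoic acid (half esters, ω-acyloxy acids), here in its alternating-polarity variant in acetone. No ring is closed and no stereocentre is formed, so neither a mode of closure nor a stereocontrol element is needed. Cross- against homo-coupling is only statistical, so cheap 6 is used in excess to channel 5 into 7, and the two symmetrical homodimers (a poorly soluble, non-polar C34 alkane and a clearly more polar C14 bis-benzoate) should be removable by filtration and chromatography. Radical coupling against cation chemistry (Hofer–Moest pathway) is secured by the substrate, because both radical carbons are primary, unbranched and free of α-heteroatoms. Arene oxidation is held off because the ring of 5 bears only one CO2R and two OAc groups and no free OH, the methanol-free carboxylic acid/carboxylate buffer and the polarity switching (no lasting basic layer at an electrode) should spare the aryl acetates, and the excess free acid as cathodic proton source should keep the esters from being reduced.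

Step 5
Reactants: 7 tetracosyl 2,3-bis(acetyloxy)benzoate
Product: 8 Gentiside K (tetracosyl 2,3-dihydroxybenzoate)
Conditions: pyrrolidine (2.5 equiv), THF, Ar, 0 °C to rt; then 1 M aq. citric acid
Reagents that add atoms: none
Why: This is a chemoselective aminolysis of aryl acetates, because a phenoxide leaves far more readily than an alkoxide, the conjugated alkyl benzoate is deactivated further once the ortho-OH is free, and the absence of an alcohol solvent excludes transesterification.

**Compound list**
1 | 2,3-dihydroxybenzoic acid | OC(=O)c1cccc(O)c1O | starting material
2 | tert-butyl 8-bromooctanoate | CC(C)(C)OC(=O)CCCCCCCBr | starting material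
3 | tert-butyl 8-[(2,3-dihydroxybenzoyl)oxy]octanoate | CC(C)(C)OC(=O)CCCCCCCOC(=O)c1cccc(O)c1O | intermediate
4 | tert-butyl 8-{[2,3-bis(acetyloxy)benzoyl]oxy}octanoate | CC(C)(C)OC(=O)CCCCCCCOC(=O)c1cccc(OC(C)=O)c1OC(C)=O | intermediate
5 | 8-{[2,3-bis(acetyloxy)benzoyl]oxy}octanoic acid | OC(=O)CCCCCCCOC(=O)c1cccc(OC(C)=O)c1OC(C)=O | intermediate
6 | stearic acid (octadecanoic acid) | CCCCCCCCCCCCCCCCCC(=O)O | starting material
7 | tetracosyl 2,3-bis(acetyloxy)benzoate | CCCCCCCCCCCCCCCCCCCCCCCCOC(=O)c1cccc(OC(C)=O)c1OC(C)=O | intermediate
8 | Gentiside K (tetracosyl 2,3-dihydroxybenzoate) | CCCCCCCCCCCCCCCCCCCCCCCCOC(=O)c1cccc(O)c1O | target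

**Total step count:** 5. **Longest linear sequence:** 5 (1 → 3 → 4 → 5 → 7 → 8).

**Steps most likely to fail**

Step 4.
- Risks: statistical homo-coupling may consume too much of 5. Waxy products may passivate the electrodes. Slow loss of an acetyl group would be followed by anodic oxidation of the freed phenol. Part of the radicals may be over-oxidised to cations.
- Fallback: this makes the same bond without statistics and under reducing conditions. It sets out from 5 and returns at 7.
- Activation: 5 is condensed with N-hydroxyphthalimide (DIC, cat. DMAP, CH2Cl2) to 1,3-dioxoisoindolin-2-yl 8-{[2,3-bis(acetyloxy)benzoyl]oxy}octanoate F1.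
- Organometallic partner: commercial 1-bromoheptadecane and Mg in THF give heptadecylmagnesium bromide F2. This is transmetalated completely with ZnCl2 (0.5 equiv) to diheptadecylzinc F3.
- Coupling: a nickel-catalysed decarboxylative Negishi-type alkyl–alkyl coupling of F1 with F3 should deliver 7 (NiCl2·glyme, 4,4'-di-tert-butyl-2,2'-bipyridine, THF/DMF, rt). The aryl acetates should tolerate the organozinc.

Step 5.
- Risks: aminolysis may reach the tetracosyl ester, and the freed catechol may be oxidised by air in the basic medium.
- Fallback: the head group is not unmasked on the finished ester but replaced. It sets out from 7 and returns at 8.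
- Sequence: full saponification of 7 (KOH, EtOH/THF/H2O, reflux, then HCl) gives tetracosan-1-ol F4. An Appel reaction (CBr4, PPh3, CH2Cl2) gives 1-bromotetracosane F5. F5 then alkylates the carboxylate of unprotected 1 (KHCO3, DMF/THF, N2, 65 °C), the reaction type of step 1, to give 8 with no protecting group left to remove.

Step 1.
- Risks: a phenol oxygen may be alkylated in competition, and the unprotected catechol may be oxidised by air in warm DMF.
- Fallback: the catechol is masked before the ester is made. It sets out from 1 and returns at 4, bypassing 3.
- Sequence: 1 is acetylated (Ac2O, cat. H2SO4, 60 °C, then water) to 2,3-bis(acetyloxy)benzoic acid F6. F6 is joined to commercial tert-butyl 8-hydroxyoctanoate by Steglich esterification (EDC, cat. DMAP, CH2Cl2, rt) to give 4.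

**Further compounds**
F1 | step 4 | 1,3-dioxoisoindolin-2-yl 8-{[2,3-bis(acetyloxy)benzoyl]oxy}octanoate | CC(=O)Oc1cccc(C(=O)OCCCCCCCC(=O)ON2C(=O)c3ccccc3C2=O)c1OC(C)=O
F2 | step 4 | heptadecylmagnesium bromide | CCCCCCCCCCCCCCCCC[Mg]Br
F3 | step 4 | diheptadecylzinc | CCCCCCCCCCCCCCCCC[Zn]CCCCCCCCCCCCCCCCC
F4 | step 5 | tetracosan-1-ol | CCCCCCCCCCCCCCCCCCCCCCCCO
F5 | step 5 | 1-bromotetracosane | CCCCCCCCCCCCCCCCCCCCCCCCBr
F6 | step 1 | 2,3-bis(acetyloxy)benzoic acid | CC(=O)Oc1cccc(C(=O)O)c1OC(C)=O
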